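**Plan**

- Retrosynthesis: the ester C–O bond between the diol and the (Z)-2-(hydroxymethyl)but-2-enoyl unit is cut first. In the diol (C1 = benzylic carbinol carbon, C2 = neighbouring methine, C3 = oxymethylene carbon) the C1–O bond is traced to a C1–Si bond and, with the C2–H bond, to a C1=C2 alkene. That alkene is cut by olefination and the C2–CH2(cinnamyl) bond by enolate alkylation.
- Enabling feature: C1 carries oxygen, C2 carries hydrogen, and the oxygen on C3 lies two bonds from C2. An O–SiMe2–H group on that oxygen can therefore add across C1=C2 and close the five-membered ring O–Si–C1–C2–C3 (a 1-oxa-2-silacyclopentane), the only ring the route makes; oxidation of its C1–Si bond opens it to the 1,3-diol.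
- Forward order: a cinnamyl bromide alkylates a trifluoroethyl phosphonoacetate; Z-selective olefination of 3,4-dimethoxybenzaldehyde and reduction give the Z allylic alcohol; silylation and rhodium-catalysed ring closure give the silacycle; oxidation gives the diol; the separately made O-silyl acid is joined to the primary hydroxyl, and desilylation ends the route.
- Stereochemistry: C1 and C2 are set together in the ring closure, their relative configuration by syn addition to the Z alkene and their absolute configuration by the chiral diphosphine on rhodium. C–Si oxidation retains C1. The E styrene comes from the starting alcohol, and the Z butenoate from (Z)-2-iodobut-2-en-1-ol through lithiation and carboxylation with retention.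

Key step: step 6

Assumption: the sense of induction of a BINAP antipode on this Z-trisubstituted silyl ether cannot be assigned in advance from the disubstituted cases; the antipode leading to the (3S,4R) ring is fixed in a trial, and the route is written for it.

**Route**

Step 1
Reactants: 1 (E)-3-(4-methoxyphenyl)prop-2-en-1-ol
Product: 2 (E)-1-(3-bromoprop-1-enyl)-4-methoxybenzene
Conditions: PBr3 (0.4 equiv), Et2O, 0 °C; cold aqueous NaHCO3 wash, used at once without chromatography
Reagents that add atoms: phosphorus tribromide, BrP(Br)Br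
Why: Bromination of a primary allylic alcohol with PBr3 (SN2 displacement of a phosphite ester by bromide) is routine for cinnamyl alcohols and keeps the E alkene, and the labile electron-rich bromide is not stored.

Step 2
Reactants: 3 methyl 2-[bis(2,2,2-trifluoroethoxy)phosphoryl]acetate; 2 (E)-1-(3-bromoprop-1-enyl)-4-methoxybenzene
Product: 5 methyl (E)-2-[bis(2,2,2-trifluoroethoxy)phosphoryl]-5-(4-methoxyphenyl)pent-4-enoate (racemic), via sodium phosphonate enolate 4 (not isolated)
Conditions: 3 (1.3 equiv), NaH (1.2 equiv), THF, 0 °C; then 2, 0 °C to rt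
Reagents that add atoms: none
Why: SN2 C-alkylation of a stabilised phosphonoacetate enolate by a reactive allylic bromide is well established, the excess of 3 should hold back double alkylation, and the new stereocentre is racemic and is erased in step 3.

Step 3
Reactants: 5 methyl (E)-2-[bis(2,2,2-trifluoroethoxy)phosphoryl]-5-(4-methoxyphenyl)pent-4-enoate; 6 3,4-dimethoxybenzaldehyde
Product: 8 methyl (2Z,4E)-2-[(3,4-dimethoxyphenyl)methylidene]-5-(4-methoxyphenyl)pent-4-enoate (aryl cis to the ester), via potassium phosphonate carbanion 7 (not isolated)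
Conditions: KN(SiMe3)2, 18-crown-6, THF, −78 °C; then 6, −78 °C
Reagents that add atoms: none
Why: Still–Gennari variant of the Horner–Wadsworth–Emmons olefination, in which the electron-poor trifluoroethyl phosphonate with a dissociated potassium counter-ion eliminates quickly from the kinetic adduct and so places the aryl group cis to the ester (2Z), the geometry the ring closure needs.

Step 4
Reactants: 8 methyl (2Z,4E)-2-[(3,4-dimethoxyphenyl)methylidene]-5-(4-methoxyphenyl)pent-4-enoate
Product: 9 (2Z,4E)-2-[(3,4-dimethoxyphenyl)methylidene]-5-(4-methoxyphenyl)pent-4-en-1-ol (aryl cis to CH2OH)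
Conditions: i-Bu2AlH (2.5 equiv), CH2Cl2, −78 °C
Reagents that add atoms: none
Why: 1,2-Reduction of an α,β-unsaturated ester to the allylic alcohol by i-Bu2AlH at low temperature is standard and should leave both alkenes and their geometries untouched.

Step 5
Reactants: 9 (2Z,4E)-2-[(3,4-dimethoxyphenyl)methylidene]-5-(4-methoxyphenyl)pent-4-en-1-ol
Product: 10 {[(2Z,4E)-2-[(3,4-dimethoxyphenyl)methylidene]-5-(4-methoxyphenyl)pent-4-enyl]oxy}dimethylsilane
Conditions: (HMe2Si)2NH (1.5 equiv), THF, 50 °C; volatiles removed under vacuum, used without chromatography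
Reagents that add atoms: 1,1,3,3-tetramethyldisilazane, C[SiH](C)N[SiH](C)C
Why: O-Silylation of a primary alcohol with a disilazane gives the hydrosilyl ether with ammonia as the only by-product, so that no halide or amine salt is carried into the cationic rhodium step.

Step 6
Reactants: 10 {[(2Z,4E)-2-[(3,4-dimethoxyphenyl)methylidene]-5-(4-methoxyphenyl)pent-4-enyl]oxy}dimethylsilane
Product: 11 (3S,4R)-3-(3,4-dimethoxyphenyl)-4-[(E)-3-(4-methoxyphenyl)prop-2-enyl]-2,2-dimethyl-1-oxa-2-silacyclopentane (3,4-cis)
Conditions: [Rh(nbd)2]BF4 (3 mol %), BINAP (3.3 mol %, enantiomer chosen for the configuration of 11), H2 then argon purge; 10, acetone, 25 to 50 °C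
Reagents that add atoms: none
Why: Proposed new method: the Si–H bond of 10 adds oxidatively to the cationic monovalent rhodium–BINAP fragment, the tethered C1=C2 alkene coordinates and inserts into the Rh–H or Rh–Si bond, and reductive elimination of the remaining bond completes a net syn addition of silicon and hydrogen; the closest known reaction type is the rhodium–diphosphine-catalysed asymmetric intramolecular hydrosilylation of hydrosilyl ethers of allylic alcohols, established for 1,2- and 1,1-disubstituted alkenes but not for a trisubstituted styrene that sets two stereocentres. The ring closes in the 5-endo-trig mode, silicon bonding to benzylic C1 and hydrogen to C2, because bonding of silicon to C2 would demand a four-membered ring. The absolute configuration at C1 (S on the ring, C3) and C2 (R on the ring, C4) should follow from the alkene face that the chiral diphosphine presents to rhodium, and their relative configuration (aryl and cinnamyl groups cis on the ring) from the Z geometry of 10 combined with syn addition. The step needs site selectivity for C1=C2 over the remote E-styrene and must outrun rhodium hydride-mediated migration of the skipped diene; the short tether should secure the first, since the remote alkene can be reached only through a 6-exo or 7-endo closure that is expected to be slower, and the styrenyl character of C1=C2, which favours insertion toward a benzylic carbon–rhodium bond, supports the second.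

Step 7
Reactants: 11 (3S,4R)-3-(3,4-dimethoxyphenyl)-4-[(E)-3-(4-methoxyphenyl)prop-2-enyl]-2,2-dimethyl-1-oxa-2-silacyclopentane
Product: 12 (1S,2R)-1-(3,4-dimethoxyphenyl)-2-[(E)-3-(4-methoxyphenyl)prop-2-enyl]propane-1,3-diol
Conditions: 30% H2O2, KF, KHCO3, THF/MeOH (1:1), rt
Reagents that add atoms: hydrogen peroxide, OO
Why: Tamao oxidation of an alkoxysilane, in which fluoride-activated silicon takes up hydroperoxide and the benzylic carbon migrates from silicon to oxygen with retention, so C1 keeps its configuration while the Si–O bond is hydrolysed to the primary alcohol and the non-conjugated alkene is inert to basic peroxide.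

Step 8
Reactants: 13 (E)-but-2-enal
Product: 14 (Z)-2-iodobut-2-enal (methyl cis to iodine)
Conditions: I2, K2CO3, DMAP (0.2 equiv), THF/H2O (1:1), rt
Reagents that add atoms: iodine, II
Why: α-Iodination of an enal by a Baylis–Hillman-type sequence (conjugate addition of DMAP, iodination of the enolate, elimination of the catalyst) is known for simple enals and should give the thermodynamically preferred Z isomer.

Step 9
Reactants: 14 (Z)-2-iodobut-2-enal
Product: 15 (Z)-2-iodobut-2-en-1-ol
Conditions: NaBH4, MeOH, 0 °C
Reagents that add atoms: none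
Why: Chemoselective 1,2-reduction of an aldehyde by borohydride, which leaves the vinyl iodide and its geometry alone.

Step 10
Reactants: 15 (Z)-2-iodobut-2-en-1-ol
Product: 16 (Z)-tert-butyl[(2-iodobut-2-enyl)oxy]dimethylsilane
Conditions: TBSCl, imidazole, CH2Cl2, 0 °C to rt
Reagents that add atoms: tert-butyl(chloro)dimethylsilane, CC(C)(C)[Si](C)(C)Cl
Why: Standard imidazole-promoted silyl ether protection of a primary allylic alcohol.

Step 11
Reactants: 16 (Z)-tert-butyl[(2-iodobut-2-enyl)oxy]dimethylsilane
Product: 18 (Z)-2-[(tert-butyldimethylsilyloxy)methyl]but-2-enoic acid (methyl cis to the carboxyl group), via vinyllithium 17 (not isolated)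
Conditions: t-BuLi (2.1 equiv), Et2O, −78 °C; then dry CO2, −78 to 0 °C; cold 1 M HCl to pH 3
Reagents that add atoms: carbon dioxide, O=C=O
Why: Iodine–lithium exchange gives an alkenyllithium that is configurationally stable at −78 °C, and its carboxylation proceeds with retention, so the methyl group ends cis to the carboxyl group (2Z), while the low temperature should hold back loss of silanolate and silyl migration.

Step 12
Reactants: 18 (Z)-2-[(tert-butyldimethylsilyloxy)methyl]but-2-enoic acid; 12 (1S,2R)-1-(3,4-dimethoxyphenyl)-2-[(E)-3-(4-methoxyphenyl)prop-2-enyl]propane-1,3-diol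
Product: 20 (2R,3S)-3-(3,4-dimethoxyphenyl)-3-hydroxy-2-[(E)-3-(4-methoxyphenyl)prop-2-enyl]propyl (Z)-2-[(tert-butyldimethylsilyloxy)methyl]but-2-enoate, via acid chloride 19 (not isolated)
Conditions: 18 (1.1 equiv), 1-chloro-N,N,2-trimethylprop-1-en-1-amine (1.0 equiv), CH2Cl2, 0 °C; then 12, 2,4,6-collidine, CH2Cl2, −40 to 0 °C
Reagents that add atoms: none
Why: Acylation of an alcohol by an acid chloride formed under neutral conditions with the α-chloroenamine, in which the hindered, non-nucleophilic collidine cannot add to the enoyl chloride and so should not isomerise the Z alkene, and at low temperature the unhindered primary hydroxyl should react ahead of the secondary benzylic one next to a branched carbon.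

Step 13
Reactants: 20 (2R,3S)-3-(3,4-dimethoxyphenyl)-3-hydroxy-2-[(E)-3-(4-methoxyphenyl)prop-2-enyl]propyl (Z)-2-[(tert-butyldimethylsilyloxy)methyl]but-2-enoate
Product: 21 (2R,3S)-3-(3,4-dimethoxyphenyl)-3-hydroxy-2-[(E)-3-(4-methoxyphenyl)prop-2-enyl]propyl (Z)-2-(hydroxymethyl)but-2-enoate
Conditions: HF·pyridine, pyridine, THF, 0 °C to rt
Reagents that add atoms: none
Why: Fluoride cleavage of a primary silyl ether under buffered conditions, which avoids the basic medium that promotes 1,3-acyl migration to the benzylic hydroxyl and should leave the ester, both alkenes and the stereocentres unchanged.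

**Compound list**

1 | (E)-3-(4-methoxyphenyl)prop-2-en-1-ol | OC/C=C/c1ccc(OC)cc1 | starting material
2 | (E)-1-(3-bromoprop-1-enyl)-4-methoxybenzene | BrC/C=C/c1ccc(OC)cc1 | intermediate
3 | methyl 2-[bis(2,2,2-trifluoroethoxy)phosphoryl]acetate | COC(=O)CP(=O)(OCC(F)(F)F)OCC(F)(F)F | starting material
4 | sodium enolate of methyl 2-[bis(2,2,2-trifluoroethoxy)phosphoryl]acetate | [Na+].COC(=O)[CH-]P(=O)(OCC(F)(F)F)OCC(F)(F)F | intermediate
5 | methyl (E)-2-[bis(2,2,2-trifluoroethoxy)phosphoryl]-5-(4-methoxyphenyl)pent-4-enoate (racemic) | COC(=O)C(C/C=C/c1ccc(OC)cc1)P(=O)(OCC(F)(F)F)OCC(F)(F)F | intermediate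
6 | 3,4-dimethoxybenzaldehyde | COc1ccc(C=O)cc1OC | starting material
7 | potassium salt of 5 (carbanion at C2) | [K+].COC(=O)[C-](C/C=C/c1ccc(OC)cc1)P(=O)(OCC(F)(F)F)OCC(F)(F)F | intermediate
8 | methyl (2Z,4E)-2-[(3,4-dimethoxyphenyl)methylidene]-5-(4-methoxyphenyl)pent-4-enoate | COC(=O)/C(=C\c1ccc(OC)c(OC)c1)C/C=C/c1ccc(OC)cc1 | intermediate
9 | (2Z,4E)-2-[(3,4-dimethoxyphenyl)methylidene]-5-(4-methoxyphenyl)pent-4-en-1-ol | OC/C(=C\c1ccc(OC)c(OC)c1)C/C=C/c1ccc(OC)cc1 | intermediate
10 | {[(2Z,4E)-2-[(3,4-dimethoxyphenyl)methylidene]-5-(4-methoxyphenyl)pent-4-enyl]oxy}dimethylsilane | C[SiH](C)OC/C(=C\c1ccc(OC)c(OC)c1)C/C=C/c1ccc(OC)cc1 | intermediate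
11 | (3S,4R)-3-(3,4-dimethoxyphenyl)-4-[(E)-3-(4-methoxyphenyl)prop-2-enyl]-2,2-dimethyl-1-oxa-2-silacyclopentane | C[Si]1(C)OC[C@@H](C/C=C/c2ccc(OC)cc2)[C@H]1c1ccc(OC)c(OC)c1 | intermediate
12 | (1S,2R)-1-(3,4-dimethoxyphenyl)-2-[(E)-3-(4-methoxyphenyl)prop-2-enyl]propane-1,3-diol | OC[C@@H](C/C=C/c1ccc(OC)cc1)[C@H](O)c1ccc(OC)c(OC)c1 | intermediate
13 | (E)-but-2-enal | C/C=C/C=O | starting material
14 | (Z)-2-iodobut-2-enal | C/C=C(\I)C=O | intermediate
15 | (Z)-2-iodobut-2-en-1-ol | C/C=C(\I)CO | intermediate
16 | (Z)-tert-butyl[(2-iodobut-2-enyl)oxy]dimethylsilane | C/C=C(\I)CO[Si](C)(C)C(C)(C)C | intermediate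
17 | (E)-[1-(tert-butyldimethylsilyloxy)but-2-en-2-yl]lithium (lithium cis to methyl) | [Li]/C(=C\C)CO[Si](C)(C)C(C)(C)C | intermediate
18 | (Z)-2-[(tert-butyldimethylsilyloxy)methyl]but-2-enoic acid | C/C=C(/CO[Si](C)(C)C(C)(C)C)C(=O)O | intermediate
19 | (Z)-2-[(tert-butyldimethylsilyloxy)methyl]but-2-enoyl chloride | C/C=C(/CO[Si](C)(C)C(C)(C)C)C(Cl)=O | intermediate
20 | (2R,3S)-3-(3,4-dimethoxyphenyl)-3-hydroxy-2-[(E)-3-(4-methoxyphenyl)prop-2-enyl]propyl (Z)-2-[(tert-butyldimethylsilyloxy)methyl]but-2-enoate | C/C=C(/CO[Si](C)(C)C(C)(C)C)C(=O)OC[C@@H](C/C=C/c1ccc(OC)cc1)[C@H](O)c1ccc(OC)c(OC)c1 | intermediate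
21 | (2R,3S)-3-(3,4-dimethoxyphenyl)-3-hydroxy-2-[(E)-3-(4-methoxyphenyl)prop-2-enyl]propyl (Z)-2-(hydroxymethyl)but-2-enoate | C/C=C(/CO)C(=O)OC[C@@H](C/C=C/c1ccc(OC)cc1)[C@H](O)c1ccc(OC)c(OC)c1 | target

**Count and risks**

Total steps: 13. Longest linear sequence: 9 steps (steps 1 to 7, then 12 and 13); the acid branch (steps 8 to 11) joins at step 12.

Step 6 (bears the label). The closure may stall at the hindered trisubstituted alkene, may go instead onto the remote styrene, may be preceded by hydride-mediated alkene migration or loss of the Z geometry, or may show poor enantioface discrimination. The fallback is an auxiliary-controlled aldol route of known chemistry that sets out from aldehyde 6 and returns at diol 12. (S)-4-Benzyloxazolidin-2-one is N-acylated with pent-4-enoyl chloride (n-BuLi, THF, −78 °C) to give (S)-4-benzyl-3-(pent-4-enoyl)oxazolidin-2-one F1. Its Z boron enolate (Bu2BOTf, i-Pr2NEt, CH2Cl2, −78 to 0 °C) adds to 6 through a chair transition state to give the syn aldol adduct (S)-4-benzyl-3-[(2S)-2-[(S)-(3,4-dimethoxyphenyl)(hydroxy)methyl]pent-4-enoyl]oxazolidin-2-one F2. Reductive removal of the auxiliary (LiBH4, THF, MeOH, 0 °C) gives (1S,2R)-1-(3,4-dimethoxyphenyl)-2-(prop-2-enyl)propane-1,3-diol F3. Cross-metathesis of F3 with 4-methoxystyrene (second-generation Grubbs catalyst, RuCl2(=CHPh)(PCy3)(H2IMes), CH2Cl2, 40 °C) then installs the E-styrene and gives 12.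

Step 12. Acylation may fail to discriminate between the two hydroxyl groups, or the activated enoyl group may isomerise from Z to E. The fallback forms the ester bond from the other side, by carboxylate alkylation; it sets out from diol 12 and returns at ester 20. The primary hydroxyl of 12 is sulfonylated selectively (TsCl, Et3N, catalytic Me3N·HCl, CH2Cl2, 0 °C) to give (2R,3S)-3-(3,4-dimethoxyphenyl)-3-hydroxy-2-[(E)-3-(4-methoxyphenyl)prop-2-enyl]propyl 4-methylbenzenesulfonate F4. Displacement by the caesium salt of acid 18 (Cs2CO3, DMF, 50 °C) then gives 20 without any activation of the unsaturated acyl group.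

Step 2. The electron-rich bromide may decompose before it is consumed, or the phosphonate may be alkylated twice. The fallback makes the same C–C bond by palladium-catalysed allylic substitution; it sets out from alcohol 1 and returns at phosphonate 5. Alcohol 1 is acetylated (Ac2O, pyridine) to give (E)-3-(4-methoxyphenyl)prop-2-enyl acetate F5, a stable electrophile. Enolate 4 then attacks the π-allyl complex that zerovalent palladium forms from F5 (Pd(PPh3)4, THF, rt to 50 °C) at its unsubstituted terminus (Tsuji–Trost reaction) to give 5.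

**Further compounds**

F1 | step 6 | (S)-4-benzyl-3-(pent-4-enoyl)oxazolidin-2-one | C=CCCC(=O)N1[C@@H](Cc2ccccc2)COC1=O
F2 | step 6 | (S)-4-benzyl-3-[(2S)-2-[(S)-(3,4-dimethoxyphenyl)(hydroxy)methyl]pent-4-enoyl]oxazolidin-2-one | O=C([C@@H](CC=C)[C@H](O)c1ccc(OC)c(OC)c1)N1[C@@H](Cc2ccccc2)COC1=O
F3 | step 6 | (1S,2R)-1-(3,4-dimethoxyphenyl)-2-(prop-2-enyl)propane-1,3-diol | OC[C@@H](CC=C)[C@H](O)c1ccc(OC)c(OC)c1
F4 | step 12 | (2R,3S)-3-(3,4-dimethoxyphenyl)-3-hydroxy-2-[(E)-3-(4-methoxyphenyl)prop-2-enyl]propyl 4-methylbenzenesulfonate | Cc1ccc(cc1)S(=O)(=O)OC[C@@H](C/C=C/c1ccc(OC)cc1)[C@H](O)c1ccc(OC)c(OC)c1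
F5 | step 2 | (E)-3-(4-methoxyphenyl)prop-2-enyl acetate | CC(=O)OC/C=C/c1ccc(OC)cc1
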